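**The leftover.** On a one-for-one count, amber, the flask asked about, keeps a leftover of both reagents. A reading of 56% leaves 44.0% of the electrophile and, in the same measure, 54.0% of nucleophile, yet the readings seem to level off.

all flasks: electrophile 11 mM; nucleophile 12.1 mM

| charge | free base | temperature | remark | time |
|---|---|---|---|---|
| amber | 8.8 mM | −20 °C | the very flask that is asked about, followed so far |  |
| violet | 8.8 mM | −25 °C | run made earlier |  |
| flask | 8.80 mM | −20 °C |  | 15 min |

- amber (time / min: target / %): 1.33: 50; 4.00: 54; 8.00: 56; 10.0: 54; 15.0: 58
- violet (time / min: target / %): 1.33: 41; 4.00: 56; 8.00: 53; 10.0: 57; 15.0: 56

(each reading ± 1.5 percentage points)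

- theta: at 15 min raise the temperature by 25 K, then wait 30 min
- gamma: at 15 min take out 90% of the target then present, then wait 30 min
- beta: change nothing and wait 30 min more
- epsilon: at 15 min add free base, 100% of the amount charged, then wait 30 min
- alpha: at 15 min add free base, 50.0% of the amount charged, then wait 30 min

- removed target is counted in
- additions bring no volume worth counting

* target, in percent of the electrophile first charged, at 15 min
* the option that brings most further target ("none" if no option brings more than 2 percentage points) (theta / gamma / beta / epsilon / alpha / none)
* target present, with what was taken out counted in, in percent of the electrophile first charged, after theta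
* target present, with what was taken out counted in, in percent of the electrophile first charged, after beta

**The ceiling.** So I change the count. I suppose each target costs two nucleophile: one built in, one lost to what the step sets free. The two-for-one ceiling, the share of electrophile that can become target at that price, is then half the nucleophile charge over the electrophile charge: 55.0%. Amber reads 54% to 58% from 4.00 min on. On this count the nucleophile, charged at 1.10 equivalents, is the limiting reagent.

**Time.** Amber's readings lie near the ceiling from 4.00 min on. Its last reading stands 4 percentage points above the one at 4.00 min, but the scatter is 1.5 points, and violet reads 56% at both 4.00 min and 15.0 min. I expect no gain from beta.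

**Temperature.** Violet, at −25 °C, starts lower, 41% against 50%, and ends at the same height within scatter. The ceiling holds no temperature, so I expect no gain from theta.

**Removal.** Taking out target returns no nucleophile on my count, so I expect no gain from gamma.

**Base.** Amber is charged with free base at 80.0% of the electrophile, and its readings still lie near the ceiling. I count the base a bystander, so I expect no gain from alpha or epsilon.

**My commitment.** I say 55.0% at 15 min, the same after theta and beta, and none as the best option. The forecast differs on the choice: it gives 55.5% now, 55.5% after theta, 55.5% after beta and names epsilon, saying “Adding base should restart the reaction”.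

**The result.** Amber stands at 58.5%, 3.5 points over my ceiling. Beta reaches 63.7% and theta 70.1%, so theta is best, bringing 12 points, and my none is wrong.

    nucleophile + acid set free ⇌ protonated nucleophile, settled at all times (K = 7.59 × 10⁵ M⁻¹, ΔH = −40.0 kJ mol⁻¹)
    electrophile + acid set free → side product (k = 1.77 M⁻¹ s⁻¹, Ea = 51.0 kJ mol⁻¹)
    acid set free + free base ⇌ salt of the base, settled at all times (K = 190 M⁻¹, ΔH = −45.0 kJ mol⁻¹)
    electrophile + nucleophile → acid set free + target (k = 1.66 M⁻¹ s⁻¹, Ea = 36.0 kJ mol⁻¹)
    (constants at −20 °C)

**The slowdown.** In amber, the half-life of electrophile by the making of target grows from 0.58 min as charged to 110 min at 15.0 min, with free nucleophile at 0.53% of its charge and 46.2% of that charge as protonated nucleophile. At that time the making of target uses electrophile at 0.52 of the rate of its loss to side product.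

**Second flask.** With 21 mM of nucleophile, the ceiling gives 95.5%. That neighbour flask stands at 94.4% at 15 min.

The numbers in the tables come from a simulation from invented constants; noise was put on by code.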